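**Two runs.** The theta run, with 2 equiv of partner, has more isomer of the product than the delta run with 1 equiv: 22.3% against 11.5% at 1.00 h. Their other charges are equal, so in these two runs more partner goes with faster formation of isomer of the product. Before I let the delta flask run on, I want to know whether changing its partner would also change what it makes.

| flask | starting material | partner | other conformer | remark | time |
|---|---|---|---|---|---|
| delta | 0.45 M | 1 equiv | 1 equiv | the very flask that is asked about, followed so far |  |
| theta | 0.45 M | 2 equiv | 1 equiv | run made earlier |  |
| flask | 0.45 M | 1.00 equiv | 1.00 equiv |  | 8.0 h |

| run | time / h | isomer of the product / % | target / % |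
|---|---|---|---|
| delta | 0.333 | 5.8 | 1.3 |
| delta | 0.500 | 7.6 | 4.4 |
| delta | 0.667 | 10.6 | 5.5 |
| delta | 1.00 | 11.5 | 7.4 |
| delta | 1.50 | 15.0 | 7.3 |
| delta | 2.50 | 20.9 | 7.4 |
| delta | 4.00 | 23.6 | 11.9 |
| theta | 0.500 | 12.8 | 5.0 |
| theta | 1.00 | 22.3 | 11.1 |
| theta | 1.33 | 25.8 | 11.8 |
| theta | 2.00 | 32.2 | 16.2 |
| theta | 2.50 | 35.4 | 16.7 |
| theta | 3.00 | 36.7 | 19.1 |

(readings scatter by 1 percentage point)

1. ratio of isomer of the product to target at 3.0 min
2. ratio of isomer of the product to target at 30 min
3. ratio of isomer of the product to target at 8.0 h
4. which of isomer of the product and target there is more of at 8.0 h

**The split.** A single early ratio is poor: the first delta target reading is 1.3%, with a scatter of 1 percentage point. So I sum each run. The delta run gives 2.10 for the summed isomer of the product over the summed target, the selectivity factor I call the split. The theta run gives 2.07.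

**The decision.** I treat the effect of the partner as a small correction to the split and compute that correction: the split read off the delta run stands 0.0342 above the one read off the theta run, which has twice the partner. The scatter of the target sum in the delta run alone allows about 0.123, so the correction is smaller than its uncertainty. I leave the partner at 1.00 equiv and expect a ratio near 2.10 at 3.0 min, 30 min and 8.0 h, with isomer of the product ahead.

**The forecast.** The forecast gives 2.3, 2.15 and 2 at those times, with isomer of the product ahead, and holds that “the conformers appear to equilibrate quickly”. My flat split lies below its middle figure and above its last.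

**The flask.** The ratios come out at 2.30, 2.15 and 2.42, with isomer of the product ahead, 29.4% against 12.1% of target.

    starting material ⇌ other conformer (K = 0.970, k = 2.10 h⁻¹)
    starting material + partner ⇌ target (K = 16.0 L mol⁻¹, k = 0.380 L mol⁻¹ h⁻¹)
    partner + other conformer → isomer of the product (k = 0.890 L mol⁻¹ h⁻¹)
    other conformer ⇌ dormant form (K = 2.80, k = 0.370 h⁻¹)

**What happened.** In this flask the partner still stood at 68.5% of its charge at 0.800 h, and the turnover up to 8.0 h reached its midpoint at 1.31 h for the step to isomer of the product and 1.36 h for the step to dormant form. By 8.00 h the partner was down to 16.9% of its charge, the dormant form held 33.2% of the starting material and other conformer charged, and the ratio stood 0.320 above the split I read off the delta run. In a neighbouring flask charged with 0.400 equiv of partner, its other charges as in this flask, the split read off the delta run gives 2.10 again as my reckoning. The computed ratio there is 2.46 at 8.0 h, with 12.7% of isomer of the product and 5.18% of target.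

The data are calculated on assumed constants; noise was put on by code.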